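## Structural features

The target is a bicyclic diterpenoid diester of the labdane type. Ring A (C1–C5, C10) is saturated and carries the gem-dimethyl group at C4; ring B (C5–C10) is a cyclohexene with its double bond at C6=C7, and the two rings are trans-fused. Ring B carries four contiguous stereocentres: C5 (H), C10 (quaternary, methyl C20), C9 (side chain) and C8 (methyl ester C17). C20 is cis to C11, C17 is trans to C11, and the absolute configuration (5R,8S,9R,10S) is that of the ent-labdane series. The side chain C11–C16 on C9 ends in a trisubstituted (13E)-enoate in which the acetoxymethyl carbon C16 is trans and the C12 methylene cis to the ester carbon C15. The fragile points are C8, whose hydrogen is both allylic and alpha to an ester (epimerisation, or migration of the 6,7-double bond into conjugation), the allylic acetate, and the coexistence of two methyl esters and an acetate. The real difficulty is the dense ring B: a quaternary carbon that is syn-diaxial to a C4 methyl group and is flanked by three further stereocentres, all in one enantiomeric series. The 6,7-double bond lies between C5 and C8, so ring B is the retron of a [4+2] union of a C5=C6–C7=C8 diene with a C9=C10 dienophile. Because C5 and C10 are also joined through C4–C1, one acyclic trienoyl chain can close rings A and B together.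

## Logic of the disconnections

**27 back to 23 (through 26, 25, 24).** No skeletal bond is cut; the O–CH3 bond and the carbonyl of the C17 ester are taken back to the silyl-protected carbinol. The reason is that C8–H of the beta,gamma-unsaturated ester is the most easily lost stereocentre, so the ester is made last and C8 is not acidic during the coupling and olefination steps. The demand is an oxidation of 24 that passes 25 without enolisation, a neutral methylation of 26, and a desilylation that spares the allylic acetate.

**23 back to 18 and 21 (through 22).** The C12–C13 bond (sp3–sp2) is cut. This removes the whole enoate–acetate terminus in one piece with its geometry already fixed, and it replaces a substitution at the hindered, beta-branched C11 by a coupling at the remote C12. The demand is a hydroboration that takes the vinyl group of 18 and not the ring alkene, and a coupling that retains the geometry of 21 and spares its acetate.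

**21 back to 19 (through 20).** The C13–I and C14–H bonds and the acetyl C–O bond are cut. Anti addition of hydrogen iodide to the ynoate puts iodine cis to the ester, which retention in the coupling turns into C12 cis and C16 trans to C15. The demand is kinetic anti addition without later isomerisation.

**18 back to 15 (through 16 and 17).** The C11=C12 bond is cut (methylenation of 16), and C11 is traced back through 17 to the acyl carbon of 15 by cutting the C11–N bond. The gain is that the cycloadduct needs only one added carbon to become a coupling partner. The demand is removal of the oxazolidinone from a hindered carbonyl without ring opening, and olefination of 16 without epimerisation at C9.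

**15 back to 14.** The C5–C10 and C8–C9 bonds are cut; both rings and all four stereocentres go back to three alkene geometries and one face of the dienophile. The structures were checked before use:
- The 2E, 8E, 10Z geometry of 14 does encode the target: C20 cis to C11, trans fusion, C17 trans to C11.
- The descriptors of 15 (C9 R, C8 S, C5 R in every intermediate; C10 R while C11 bears oxygen and S afterwards, by priority change only) correspond to the target. No correction was needed.

The constitution and geometry of 14 are kept. An ester-level C17 would deactivate the diene, and an E diene terminus would no longer give 15. What is tightened is the catalyst (the hexafluoroantimonate complex, the most Lewis-acidic of its family) and the way to 14, in which each alkene geometry now comes from a stereospecific step. The demand is high: endo selectivity, one pi-face, and enough reactivity from a trisubstituted dienophile and a Z diene terminus.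

**14 back to 10 and 11 (through 12 and 13), and 10 back to 9.** The N–C11 bond is cut, then the ester is restored. The imide is made last before the key step so that it is not exposed to base or palladium. The demand is acyl transfer without deconjugation of the beta-methyl enoyl unit.

**9 back to 5 and 7 (through 8).** The C1–C10 bond is cut. The dienophile end with its E geometry comes from a two-carbon-plus-methyl building block, and the tether carbons C1–C3 from the allyl group already present in 5. The demand is hydroboration of the terminal alkene in the presence of the diene, and coupling with retention.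

**7 back to 6.** The O–S bond is cut; the demand is E-selective enol sulfonylation.

**5 back to 2 and 3 (through 4).** The C6–C7 bond is cut and two hydrogens are removed from C7=C8. The Z geometry then comes from a cis semireduction of an alkyne. The demand is reduction of the conjugated triple bond only.

**2 back to 1.** The C5=C6 bond is cut; the demand is an E-selective one-carbon olefination of a hindered aldehyde.

## Other disconnections considered

**Alternative 1:** The cut is C1–C10, made on a ring B that is still aromatic.

- Forward step: the phenolate of A1 would alkylate its para carbon C10 under a chiral quaternary ammonium phase-transfer catalyst with Cs2CO3, closing ring A to give the cross-conjugated bromodienone A2. A1 is a hexasubstituted salicylate with bromine on C6, the phenol oxygen on C7, ester C17 on C8, the C11–C14 butynyl chain on C9 and methyl C20 on C10. On C5 it carries a chain joined through the quaternary C4 and ending in a mesylate at C1. One wording point is corrected: the leaving group is primary; only the point of attachment to the ring is a tertiary-alkyl carbon.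
- In favour: ring B and its substitution pattern come from an arene; the quaternary C10 is made by an intramolecular SN2 reaction that the methyl group does not slow; O-alkylation is geometrically excluded; four side-chain carbons are already present. On reactivity at the quaternary centre and on early presence of the side chain this alternative is better than the chosen plan.
- Against: facial discrimination of a flat phenolate by a chiral ion pair in alkylation with an unactivated primary sulfonate has little precedent. Attack at the ortho carbon C6 is a competing six-ring closure. A2 holds only one of the four stereocentres, so C5, C8 and C9 would rest on later face-selective reductions of hindered enone double bonds beside an alkyne, followed by removal of bromine and the C7 oxygen and installation of the 6,7-alkene. A1, a benzene with six different substituents, is itself a long synthesis.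
- Comparison: the two plans are equal in closing ring A in the key step. The chosen cycloaddition also closes ring B and fixes all four centres through alkene geometry, so in structure and step economy the alternative is judged clearly behind.

**Alternative 2:** The cut is C8–C9.

- Forward step: A3 is a ring-A-fused dihydropyran (ring atoms O, C11, C9, C10, C5, C6) with the enol ether C11=C9 and a (Z)-2-(methoxycarbonyl)vinyl group on C6. On heating, a [3,3] shift would break C6–O and form C8–C9 to give the aldehyde ester A4. One wording point is corrected: oxacycle and carbocycle are both six-membered, so this is a ring interchange through a boat-like, bicyclo[2.2.2]-type transition state and not a contraction.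
- In favour: no reagent is needed, and the C6 configuration is relayed to C8 and C9 through a cyclic transition state. In that boat the Z enoate places C17 trans to C11 as required. A4 already has C17 as the ester and C11 as an aldehyde. On predictability of the stereochemical relay and on oxidation-state economy after the key step this alternative is better than the chosen plan.
- Against: A3 must already contain the quaternary C10, the trans fusion at C5 and a defined carbinol centre at C6, so the hard centres are supplied and not made. A boat-only rearrangement of an electron-poor allyl unit needs high temperature, at which the Z enoate may isomerise and A4 may epimerise at C8 and C9.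
- Comparison: two centres and one ring are created against four centres and two rings. The shorter end game is outweighed by the longer route to A3.

**Alternative 3:** The cut is C7–C8.

- Forward step: A5 is a ring A compound with a (Z)-2-iodovinyl group on C5 and, on C10, a chain whose C9 bears the protected three-carbon arm and whose C8 is an alpha-bromo ester used as both epimers. NiBr2(dme), 4,4'-di-tert-butyl-2,2'-bipyridine and manganese powder would join the vinyl and alkyl carbons and close ring B to give A6.
- In favour: reductive cross-electrophile coupling is mild and is not held back by the substitution that slows a cycloaddition. The C8 radical lets both bromide epimers converge, and C17 is an ester from the outset. On reactivity of the key step and on the oxidation level of C17 this alternative is better. On the side chain it is equal, since the arm of A6 needs about as many steps as the vinyl group of 18.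
- Against: the key step sets only C8, and only by substrate control, while C5, C9 and the quaternary C10 must be built beforehand on a cyclohexane, which leaves the central problem unsolved. Reduction of either halide, elimination to the conjugated ester and loss of the Z vinyl iodide geometry are further risks.
- Comparison: in structure and step economy the chosen plan is ahead; in certainty of the bond-forming event itself it is behind.

Key step: step 8

Assumption: the sense of induction of the copper catalyst is assigned from the square-planar chelate model, with (S,S)-tBu-box = 2,2'-(propane-2,2-diyl)bis[(4S)-4-tert-butyl-4,5-dihydro-1,3-oxazole]; the (R,R) ligand would be used with no other change if the opposite sense were found. TBS = tert-butyl(dimethyl)silyl.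

## Route

Step 1
Reactants: 1 2,2-dimethylpent-4-enal
Product: 2 (1E)-1-iodo-3,3-dimethylhexa-1,5-diene
Conditions: CrCl2 (6 equiv), CHI3 (2 equiv), THF/1,4-dioxane, 0 °C to rt
Reagents that add atoms: iodoform, IC(I)I
Why: Takai olefination: the iodo-substituted geminal dichromium reagent formed from iodoform and divalent chromium adds to the aldehyde and eliminates to the E vinyl iodide (C5=C6), the quaternary C4 reinforcing the E preference; the isolated terminal alkene does not react.

Step 2
Reactants: 2 (1E)-1-iodo-3,3-dimethylhexa-1,5-diene; 3 tert-butyl(dimethyl)(prop-2-yn-1-yloxy)silane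
Product: 4 tert-butyl{[(4E)-6,6-dimethylnona-4,8-dien-2-yn-1-yl]oxy}dimethylsilane
Conditions: PdCl2(PPh3)2 (2 mol%), CuI (4 mol%), Et3N, THF, rt
Reagents that add atoms: none
Why: Sonogashira coupling: oxidative addition of zerovalent palladium into the vinyl C–I bond, transmetalation from the copper acetylide and reductive elimination form C6–C7 with retention of the E geometry; silyl ether and terminal alkene are spectators.

Step 3
Reactants: 4 tert-butyl{[(4E)-6,6-dimethylnona-4,8-dien-2-yn-1-yl]oxy}dimethylsilane
Product: 5 tert-butyl{[(2Z,4E)-6,6-dimethylnona-2,4,8-trien-1-yl]oxy}dimethylsilane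
Conditions: Zn dust activated with Cu(OAc)2 and AgNO3, MeOH/H2O (1:1), rt to 40 °C
Reagents that add atoms: none
Why: Boland reduction: the zinc couple reduces only the triple bond conjugated to the alkene and delivers both hydrogens to the same face, so C7=C8 is formed Z; isolated alkenes are not reduced, which protects the terminal vinyl group.

Step 4
Reactants: 6 methyl 3-oxobutanoate
Product: 7 methyl (2E)-3-{[(trifluoromethyl)sulfonyl]oxy}but-2-enoate
Conditions: Tf2O, aq Me4NOH, hexane, 5 °C
Reagents that add atoms: trifluoromethanesulfonic anhydride, O=S(=O)(OS(=O)(=O)C(F)(F)F)C(F)(F)F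
Why: Enolate O-sulfonylation: with the non-coordinating tetramethylammonium counter-ion the beta-keto ester enolate takes the extended, unchelated form with the enolate oxygen trans to the ester, and triflation fixes this as the E enol triflate; this geometry later puts the tether trans to C11.

Step 5
Reactants: 5 tert-butyl{[(2Z,4E)-6,6-dimethylnona-2,4,8-trien-1-yl]oxy}dimethylsilane; 7 methyl (2E)-3-{[(trifluoromethyl)sulfonyl]oxy}but-2-enoate
Product: 9 methyl (2E,8E,10Z)-12-(TBS-oxy)-3,7,7-trimethyldodeca-2,8,10-trienoate, via alkylborane 8 (not isolated)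
Conditions: 9-BBN, THF, 0 °C to rt; then 7, PdCl2(dppf) (5 mol%), K3PO4, H2O (few equiv), 1,4-dioxane, 60 °C
Reagents that add atoms: none
Why: B-alkyl Suzuki–Miyaura coupling: 9-BBN adds anti-Markovnikov to the monosubstituted alkene only (the conjugated 1,2-disubstituted diene is much slower), and oxidative addition into the C–OTf bond, transmetalation and reductive elimination join C1 to C10 with retention, so the chain ends trans to the ester (2E).

Step 6
Reactants: 9 methyl (2E,8E,10Z)-12-(TBS-oxy)-3,7,7-trimethyldodeca-2,8,10-trienoate
Product: 10 (2E,8E,10Z)-12-(TBS-oxy)-3,7,7-trimethyldodeca-2,8,10-trienoic acid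
Conditions: LiOH·H2O, THF/MeOH/H2O, rt to 35 °C; then 1 M HCl to pH 4, 0 °C
Reagents that add atoms: lithium hydroxide, [Li+].[OH-]
Why: Ester saponification by acyl substitution; the enoate geometry, the Z diene and the primary silyl ether are stable to aqueous LiOH at this temperature, and the acid is liberated at pH 4 in the cold to spare the allylic silyl ether.

Step 7
Reactants: 10 (2E,8E,10Z)-12-(TBS-oxy)-3,7,7-trimethyldodeca-2,8,10-trienoic acid; 11 1,3-oxazolidin-2-one
Product: 14 3-[(2E,8E,10Z)-12-(TBS-oxy)-3,7,7-trimethyldodeca-2,8,10-trienoyl]-1,3-oxazolidin-2-one, via mixed pivalic anhydride 12 (not isolated), via lithium oxazolidinide 13 (not isolated)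
Conditions: PivCl, Et3N, THF, −78 to 0 °C; then 13 (from 11, n-BuLi, THF, −78 °C), −78 to 0 °C; aq NH4Cl
Reagents that add atoms: none
Why: N-acylation through a mixed anhydride: the lithium amide 13 attacks the enoyl carbonyl of 12 because the pivaloyl carbonyl is shielded by its tert-butyl group; low temperature and the absence of free amine during acyl transfer avoid deconjugation through a vinylketene.

Step 8
Reactants: 14 3-[(2E,8E,10Z)-12-(TBS-oxy)-3,7,7-trimethyldodeca-2,8,10-trienoyl]-1,3-oxazolidin-2-one
Product: 15 3-{[(1R,2S,4aR,8aR)-2-(TBS-oxymethyl)-5,5,8a-trimethyl-1,2,4a,5,6,7,8,8a-octahydronaphthalen-1-yl]carbonyl}-1,3-oxazolidin-2-one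
Conditions: [Cu((S,S)-tBu-box)](SbF6)2 (10 mol%, from CuCl2, the ligand and AgSbF6, filtered from AgCl), CH2Cl2, rt to 40 °C
Reagents that add atoms: none
Why: Proposed new method: the imide binds divalent copper through both carbonyl oxygens in a distorted square plane, which lowers the LUMO of C9=C10 and holds the enoyl unit s-cis (the s-trans form would drive C20 into the oxazolidinone ring), and the C5–C8 diene then adds suprafacially in a concerted, asynchronous [4+2] step in which the C5–C10 bond to the beta-carbon runs ahead of C8–C9. The closest known reaction type is the bis(oxazoline)copper-catalysed type-1 intramolecular Diels–Alder reaction of (E,E,E)-trienoyl oxazolidinones to trans-fused bicycles; new here are the beta-methyl group that makes C10 quaternary and the Z diene terminus, both of which slow the reaction, which is why the most Lewis-acidic hexafluoroantimonate complex and mild warming are chosen. Ring A closes by exo-type attack of the diene terminus C5 on C10 through the four-atom tether in a chair-like fold that the gem-dimethyl group at C4 favours; ring B is the cycloadduct ring itself and closes when C8 bonds to C9. C9 is set by the catalyst: the tert-butyl group next to the bound enoyl unit covers the Si face of C9, so C8 bonds to the Re face and C9 becomes R. C10 follows from the 2E geometry, transferred suprafacially, which puts C20 cis to C11. C5 follows from the endo mode, in which the imide lies under the diene and the tether is anti to it, so H5 ends trans to C20 (trans fusion), and C8 follows from the Z geometry of C7=C8, which puts C17 inside and therefore trans to C11. The step needs endo over exo selectivity and a single pi-face: the two-point-bound acyl group on the terminal dienophile carbon secures the first and the ligand the second, while the developing diaxial contact between C20 and the axial C4 methyl and slow turnover are the main threats.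

Step 9
Reactants: 15 3-{[(1R,2S,4aR,8aR)-2-(TBS-oxymethyl)-5,5,8a-trimethyl-1,2,4a,5,6,7,8,8a-octahydronaphthalen-1-yl]carbonyl}-1,3-oxazolidin-2-one
Product: 17 [(1R,2S,4aR,8aR)-2-(TBS-oxymethyl)-5,5,8a-trimethyl-1,2,4a,5,6,7,8,8a-octahydronaphthalen-1-yl]methanol, via aldehyde 16 (not isolated)
Conditions: LiBH4, H2O (1 equiv), Et2O, 0 °C; then 1 M NaOH
Reagents that add atoms: none
Why: Reductive cleavage of an N-acyl oxazolidinone: lithium activates the exocyclic carbonyl, hydride adds there, the hemiaminal collapses to aldehyde 16 and the oxazolidinone anion, and 16 is reduced at once to 17; the medium does not epimerise C9, and silyl ether and ring alkene are inert.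

Step 10
Reactants: 17 [(1R,2S,4aR,8aR)-2-(TBS-oxymethyl)-5,5,8a-trimethyl-1,2,4a,5,6,7,8,8a-octahydronaphthalen-1-yl]methanol
Product: 16 (1R,2S,4aR,8aR)-2-(TBS-oxymethyl)-5,5,8a-trimethyl-1,2,4a,5,6,7,8,8a-octahydronaphthalene-1-carbaldehyde
Conditions: Dess–Martin periodinane, NaHCO3, CH2Cl2, 0 °C to rt
Reagents that add atoms: none
Why: Dess–Martin oxidation: ligand exchange at iodine and intramolecular proton abstraction give the aldehyde under buffered, non-enolising conditions, so C9, whose formyl group already sits in the favoured equatorial position, keeps its configuration.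

Step 11
Reactants: 16 (1R,2S,4aR,8aR)-2-(TBS-oxymethyl)-5,5,8a-trimethyl-1,2,4a,5,6,7,8,8a-octahydronaphthalene-1-carbaldehyde
Product: 18 tert-butyl{[(1R,2S,4aR,8aS)-1-ethenyl-5,5,8a-trimethyl-1,2,4a,5,6,7,8,8a-octahydronaphthalen-2-yl]methoxy}dimethylsilane
Conditions: Ph3PCH3Br, KN(SiMe3)2, THF, 0 °C; then 16, 0 °C to rt
Reagents that add atoms: methyltriphenylphosphonium bromide, C[P+](c1ccccc1)(c1ccccc1)c1ccccc1.[Br-]
Why: Wittig methylenation: the unstabilised ylide adds to the hindered aldehyde and the oxaphosphetane collapses to the vinyl group (C11=C12); addition is faster than deprotonation at C9, and the 8a descriptor changes from R to S only because C11 loses its oxygen.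

Step 12
Reactants: 19 methyl 4-hydroxybut-2-ynoate
Product: 20 methyl 4-(acetyloxy)but-2-ynoate
Conditions: Ac2O, Sc(OTf)3 (1 mol%), MeCN, 0 °C
Reagents that add atoms: acetic anhydride, CC(=O)OC(C)=O
Why: Lewis-acid-catalysed O-acetylation: Sc(OTf)3 activates the anhydride, and the absence of an amine base avoids conjugate addition to the ynoate.

Step 13
Reactants: 20 methyl 4-(acetyloxy)but-2-ynoate
Product: 21 methyl (2Z)-4-(acetyloxy)-3-iodobut-2-enoate
Conditions: NaI, AcOH, 70 °C
Reagents that add atoms: sodium iodide, [Na+].[I-]
Why: Conjugate hydroiodination: iodide adds to C13, beta to the ester, and the allenoate is protonated anti, so iodine ends cis to the ester (2Z) and the acetoxymethyl group trans; this is the kinetic isomer and the moderate temperature holds it.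

Step 14
Reactants: 18 tert-butyl{[(1R,2S,4aR,8aS)-1-ethenyl-5,5,8a-trimethyl-1,2,4a,5,6,7,8,8a-octahydronaphthalen-2-yl]methoxy}dimethylsilane; 21 methyl (2Z)-4-(acetyloxy)-3-iodobut-2-enoate
Product: 23 methyl (2E)-3-[(acetyloxy)methyl]-5-[(1R,2S,4aR,8aS)-2-(TBS-oxymethyl)-5,5,8a-trimethyl-1,2,4a,5,6,7,8,8a-octahydronaphthalen-1-yl]pent-2-enoate, via alkylborane 22 (not isolated)
Conditions: 9-BBN, THF, rt; then 21, PdCl2(dppf) (5 mol%), AsPh3, K3PO4 (3 M aq), DMF, rt
Reagents that add atoms: none
Why: B-alkyl Suzuki–Miyaura coupling: 9-BBN adds to the terminal carbon C12 of the vinyl group and leaves the hindered cis-disubstituted ring alkene, and the vinyl iodide couples with retention, so C12 takes the place of iodine cis to the ester. The descriptor changes from 2Z in 21 to 2E in 23 only because the priorities change; no stereocentre is touched and C8 is still a carbinol carbon.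

Step 15
Reactants: 23 methyl (2E)-3-[(acetyloxy)methyl]-5-[(1R,2S,4aR,8aS)-2-(TBS-oxymethyl)-5,5,8a-trimethyl-1,2,4a,5,6,7,8,8a-octahydronaphthalen-1-yl]pent-2-enoate
Product: 24 methyl (2E)-3-[(acetyloxy)methyl]-5-[(1R,2S,4aR,8aS)-2-(hydroxymethyl)-5,5,8a-trimethyl-1,2,4a,5,6,7,8,8a-octahydronaphthalen-1-yl]pent-2-enoate
Conditions: HF·pyridine, pyridine, THF, 0 °C to rt
Reagents that add atoms: none
Why: Fluoride-mediated desilylation: buffered HF·pyridine cleaves the primary silyl ether through pentacoordinate silicon and, being only weakly acidic, leaves the acetate, the methyl ester and the enoate untouched.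

Step 16
Reactants: 24 methyl (2E)-3-[(acetyloxy)methyl]-5-[(1R,2S,4aR,8aS)-2-(hydroxymethyl)-5,5,8a-trimethyl-1,2,4a,5,6,7,8,8a-octahydronaphthalen-1-yl]pent-2-enoate
Product: 26 (1R,2S,4aR,8aS)-1-{(3E)-3-[(acetyloxy)methyl]-5-methoxy-5-oxopent-3-en-1-yl}-5,5,8a-trimethyl-1,2,4a,5,6,7,8,8a-octahydronaphthalene-2-carboxylic acid, via aldehyde 25 (not isolated)
Conditions: TEMPO (0.2 equiv), PhI(OAc)2 (2.2 equiv), MeCN/H2O (1:1), rt
Reagents that add atoms: water, O
Why: Oxoammonium oxidation: the oxoammonium salt formed from TEMPO and PhI(OAc)2 oxidises the primary alcohol to aldehyde 25, whose hydrate is oxidised on to the acid in the same flask, so the enolisable beta,gamma-unsaturated aldehyde does not accumulate; the near-neutral medium protects C8 and the position of the 6,7-double bond.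

Step 17
Reactants: 26 (1R,2S,4aR,8aS)-1-{(3E)-3-[(acetyloxy)methyl]-5-methoxy-5-oxopent-3-en-1-yl}-5,5,8a-trimethyl-1,2,4a,5,6,7,8,8a-octahydronaphthalene-2-carboxylic acid
Product: 27 methyl (1R,2S,4aR,8aS)-1-{(3E)-3-[(acetyloxy)methyl]-5-methoxy-5-oxopent-3-en-1-yl}-5,5,8a-trimethyl-1,2,4a,5,6,7,8,8a-octahydronaphthalene-2-carboxylate
Conditions: Me3SiCHN2, toluene/MeOH (4:1), 0 °C
Reagents that add atoms: (trimethylsilyl)diazomethane, C[Si](C)(C)C=[N+]=[N-]
Why: Esterification with (trimethylsilyl)diazomethane: the acid protonates the reagent, methanol removes silicon, and the carboxylate is methylated by the resulting methanediazonium ion with loss of nitrogen; no base is present, so C8 is not epimerised and the acetate survives.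

## Compound list

1 | 2,2-dimethylpent-4-enal | C=CCC(C)(C)C=O | starting material
2 | (1E)-1-iodo-3,3-dimethylhexa-1,5-diene | I/C=C/C(C)(C)CC=C | intermediate
3 | tert-butyl(dimethyl)(prop-2-yn-1-yloxy)silane | C#CCO[Si](C)(C)C(C)(C)C | starting material
4 | tert-butyl{[(4E)-6,6-dimethylnona-4,8-dien-2-yn-1-yl]oxy}dimethylsilane | C=CCC(C)(C)/C=C/C#CCO[Si](C)(C)C(C)(C)C | intermediate
5 | tert-butyl{[(2Z,4E)-6,6-dimethylnona-2,4,8-trien-1-yl]oxy}dimethylsilane | C=CCC(C)(C)/C=C/C=C\CO[Si](C)(C)C(C)(C)C | intermediate
6 | methyl 3-oxobutanoate | COC(=O)CC(C)=O | starting material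
7 | methyl (2E)-3-{[(trifluoromethyl)sulfonyl]oxy}but-2-enoate | COC(=O)/C=C(\C)OS(=O)(=O)C(F)(F)F | intermediate
8 | 9-[(5E,7Z)-9-{[tert-butyl(dimethyl)silyl]oxy}-4,4-dimethylnona-5,7-dien-1-yl]-9-borabicyclo[3.3.1]nonane | C1CC2CCCC(C1)B2CCCC(C)(C)/C=C/C=C\CO[Si](C)(C)C(C)(C)C | intermediate (not isolated)
9 | methyl (2E,8E,10Z)-12-{[tert-butyl(dimethyl)silyl]oxy}-3,7,7-trimethyldodeca-2,8,10-trienoate | COC(=O)/C=C(\C)CCCC(C)(C)/C=C/C=C\CO[Si](C)(C)C(C)(C)C | intermediate
10 | (2E,8E,10Z)-12-{[tert-butyl(dimethyl)silyl]oxy}-3,7,7-trimethyldodeca-2,8,10-trienoic acid | OC(=O)/C=C(\C)CCCC(C)(C)/C=C/C=C\CO[Si](C)(C)C(C)(C)C | intermediate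
11 | 1,3-oxazolidin-2-one | O=C1NCCO1 | starting material
12 | 2,2-dimethylpropanoic (2E,8E,10Z)-12-{[tert-butyl(dimethyl)silyl]oxy}-3,7,7-trimethyldodeca-2,8,10-trienoic anhydride | CC(C)(C)C(=O)OC(=O)/C=C(\C)CCCC(C)(C)/C=C/C=C\CO[Si](C)(C)C(C)(C)C | intermediate (not isolated)
13 | lithium 2-oxo-1,3-oxazolidin-3-ide | [Li+].O=C1[N-]CCO1 | intermediate (not isolated)
14 | 3-[(2E,8E,10Z)-12-{[tert-butyl(dimethyl)silyl]oxy}-3,7,7-trimethyldodeca-2,8,10-trienoyl]-1,3-oxazolidin-2-one | O=C(/C=C(\C)CCCC(C)(C)/C=C/C=C\CO[Si](C)(C)C(C)(C)C)N1CCOC1=O | intermediate (key-step precursor)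
15 | 3-{[(1R,2S,4aR,8aR)-2-({[tert-butyl(dimethyl)silyl]oxy}methyl)-5,5,8a-trimethyl-1,2,4a,5,6,7,8,8a-octahydronaphthalen-1-yl]carbonyl}-1,3-oxazolidin-2-one | O=C(N3CCOC3=O)[C@@H]1[C@@H](CO[Si](C)(C)C(C)(C)C)C=C[C@@H]2C(C)(C)CCC[C@@]12C | intermediate (key-step product)
16 | (1R,2S,4aR,8aR)-2-({[tert-butyl(dimethyl)silyl]oxy}methyl)-5,5,8a-trimethyl-1,2,4a,5,6,7,8,8a-octahydronaphthalene-1-carbaldehyde | O=C[C@@H]1[C@@H](CO[Si](C)(C)C(C)(C)C)C=C[C@@H]2C(C)(C)CCC[C@@]12C | intermediate (not isolated in step 9, isolated in step 10)
17 | [(1R,2S,4aR,8aR)-2-({[tert-butyl(dimethyl)silyl]oxy}methyl)-5,5,8a-trimethyl-1,2,4a,5,6,7,8,8a-octahydronaphthalen-1-yl]methanol | OC[C@@H]1[C@@H](CO[Si](C)(C)C(C)(C)C)C=C[C@@H]2C(C)(C)CCC[C@@]12C | intermediate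
18 | tert-butyl{[(1R,2S,4aR,8aS)-1-ethenyl-5,5,8a-trimethyl-1,2,4a,5,6,7,8,8a-octahydronaphthalen-2-yl]methoxy}dimethylsilane | C=C[C@@H]1[C@@H](CO[Si](C)(C)C(C)(C)C)C=C[C@@H]2C(C)(C)CCC[C@@]12C | intermediate
19 | methyl 4-hydroxybut-2-ynoate | COC(=O)C#CCO | starting material
20 | methyl 4-(acetyloxy)but-2-ynoate | COC(=O)C#CCOC(C)=O | intermediate
21 | methyl (2Z)-4-(acetyloxy)-3-iodobut-2-enoate | COC(=O)/C=C(\I)COC(C)=O | intermediate
22 | 9-{2-[(1R,2S,4aR,8aS)-2-({[tert-butyl(dimethyl)silyl]oxy}methyl)-5,5,8a-trimethyl-1,2,4a,5,6,7,8,8a-octahydronaphthalen-1-yl]ethyl}-9-borabicyclo[3.3.1]nonane | C1CC2CCCC(C1)B2CC[C@@H]1[C@@H](CO[Si](C)(C)C(C)(C)C)C=C[C@@H]2C(C)(C)CCC[C@@]12C | intermediate (not isolated)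
23 | methyl (2E)-3-[(acetyloxy)methyl]-5-[(1R,2S,4aR,8aS)-2-({[tert-butyl(dimethyl)silyl]oxy}methyl)-5,5,8a-trimethyl-1,2,4a,5,6,7,8,8a-octahydronaphthalen-1-yl]pent-2-enoate | COC(=O)/C=C(\CC[C@@H]1[C@@H](CO[Si](C)(C)C(C)(C)C)C=C[C@@H]2C(C)(C)CCC[C@@]12C)COC(C)=O | intermediate
24 | methyl (2E)-3-[(acetyloxy)methyl]-5-[(1R,2S,4aR,8aS)-2-(hydroxymethyl)-5,5,8a-trimethyl-1,2,4a,5,6,7,8,8a-octahydronaphthalen-1-yl]pent-2-enoate | COC(=O)/C=C(\CC[C@@H]1[C@@H](CO)C=C[C@@H]2C(C)(C)CCC[C@@]12C)COC(C)=O | intermediate
25 | methyl (2E)-3-[(acetyloxy)methyl]-5-[(1R,2S,4aR,8aS)-2-formyl-5,5,8a-trimethyl-1,2,4a,5,6,7,8,8a-octahydronaphthalen-1-yl]pent-2-enoate | COC(=O)/C=C(\CC[C@@H]1[C@@H](C=O)C=C[C@@H]2C(C)(C)CCC[C@@]12C)COC(C)=O | intermediate (not isolated)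
26 | (1R,2S,4aR,8aS)-1-{(3E)-3-[(acetyloxy)methyl]-5-methoxy-5-oxopent-3-en-1-yl}-5,5,8a-trimethyl-1,2,4a,5,6,7,8,8a-octahydronaphthalene-2-carboxylic acid | COC(=O)/C=C(\CC[C@@H]1[C@@H](C(=O)O)C=C[C@@H]2C(C)(C)CCC[C@@]12C)COC(C)=O | intermediate
27 | methyl (1R,2S,4aR,8aS)-1-{(3E)-3-[(acetyloxy)methyl]-5-methoxy-5-oxopent-3-en-1-yl}-5,5,8a-trimethyl-1,2,4a,5,6,7,8,8a-octahydronaphthalene-2-carboxylate | COC(=O)/C=C(\CC[C@@H]1[C@@H](C(=O)OC)C=C[C@@H]2C(C)(C)CCC[C@@]12C)COC(C)=O | target

## Step count and least certain steps

Total: 17 steps. Longest linear sequence: 14 steps (steps 1, 2, 3, 5, 6, 7, 8, 9, 10, 11, 14, 15, 16, 17); steps 4, 12 and 13 make the two coupling partners.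

**Step 8 (key step, proposed new method).** The most likely failure is insufficient turnover. The trisubstituted dienophile and a diene whose s-cis form is disfavoured by the Z substituent may cyclise too slowly at temperatures where the catalyst still controls the outcome. An uncatalysed and therefore racemic pathway, a [1,5]-hydrogen shift in the Z diene, or leakage into the exo mode (which avoids the C20/C4-methyl diaxial contact) could then compete. The fallback replaces catalyst control by auxiliary control with a stronger, stoichiometric Lewis acid, a known reaction type for trienoyl oxazolidinones; it sets out from 10 and returns at 17. 10 is converted into 12 as in step 7 and used to acylate (4R)-4-benzyl-1,3-oxazolidin-2-one (deprotonated with n-BuLi), giving (4R)-4-benzyl-3-[(2E,8E,10Z)-12-(TBS-oxy)-3,7,7-trimethyldodeca-2,8,10-trienoyl]-1,3-oxazolidin-2-one F1. Me2AlCl (1.4 equiv) in CH2Cl2 at −30 to 0 °C forms the cationic aluminium chelate, a far stronger activator than the copper complex, in which the benzyl group covers the Si face of C9. The intramolecular Diels–Alder reaction should then give (4R)-4-benzyl-3-{[(1R,2S,4aR,8aR)-2-(TBS-oxymethyl)-5,5,8a-trimethyl-1,2,4a,5,6,7,8,8a-octahydronaphthalen-1-yl]carbonyl}-1,3-oxazolidin-2-one F2. Minor diastereomers can be removed at this stage, and LiBH4 as in step 9 gives 17 and returns the auxiliary.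

**Step 14.** The most likely failure is loss of the acetate, by hydrolysis in the aqueous base or by ionisation of the allylic acetate on zerovalent palladium; hydroboration next to the congested C9 may also be slow. The fallback keeps the coupling but brings the oxygen in unprotected and acetylates after all palladium and base chemistry; it sets out from 18 and 19 and returns at 23. NaI in AcOH converts 19 into methyl (2Z)-4-hydroxy-3-iodobut-2-enoate F3, whose hydroxymethyl group is trans to the ester and cannot lactonise. Coupling of 22 with F3 under the conditions of step 14 should give methyl (2E)-3-(hydroxymethyl)-5-[(1R,2S,4aR,8aS)-2-(TBS-oxymethyl)-5,5,8a-trimethyl-1,2,4a,5,6,7,8,8a-octahydronaphthalen-1-yl]pent-2-enoate F4. Ac2O and pyridine then give 23.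

**Step 5.** The most likely failure is hydrolysis of the vinylogous acyl triflate 7 by the base faster than transmetalation, or partial loss of its E geometry before coupling. The fallback builds the trisubstituted enoate by syn carbocupration of an ynoate, so that the geometry is created in the bond-forming step; it sets out from 5 and returns at 9. Hydroboration of 5 to 8 followed by NaOH/H2O2 gives (5E,7Z)-9-(TBS-oxy)-4,4-dimethylnona-5,7-dien-1-ol F5. I2, PPh3 and imidazole give tert-butyl{[(2Z,4E)-9-iodo-6,6-dimethylnona-2,4-dien-1-yl]oxy}dimethylsilane F6. Lithium–iodine exchange with t-BuLi and transmetalation with CuBr·SMe2 give the monovalent alkylcopper reagent [(5E,7Z)-9-(TBS-oxy)-4,4-dimethylnona-5,7-dien-1-yl]copper F7. Its syn addition to methyl but-2-ynoate in THF at −78 °C, with protonation in the cold, places the chain trans to the ester and gives 9.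

**Step 9.** The most likely failure is hydride attack at the ring carbonyl, opening the oxazolidinone, because the exocyclic carbonyl is shielded by the quaternary C10 and the C8 substituent. The fallback uses acyl transfer to sulfur in place of direct hydride cleavage; it sets out from 15 and returns at 16, so that step 10 is no longer needed. LiSEt (from EtSH and n-BuLi) in THF at 0 °C attacks the exocyclic carbonyl selectively and gives S-ethyl (1R,2S,4aR,8aR)-2-(TBS-oxymethyl)-5,5,8a-trimethyl-1,2,4a,5,6,7,8,8a-octahydronaphthalene-1-carbothioate F8. i-Bu2AlH in CH2Cl2 at −78 °C reduces F8 to 16.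

**Step 16.** The most likely failure is enolisation of the transient beta,gamma-unsaturated aldehyde, leading to migration of the 6,7-double bond into conjugation or epimerisation at C8, on the most advanced material. The fallback changes the order of events so that C17 is brought to the ester level on a simple intermediate, where a two-stage oxidation can be run and any conjugated isomer removed before the convergent coupling; it sets out from 18 and returns at 27.
- HF·pyridine gives [(1R,2S,4aR,8aS)-1-ethenyl-5,5,8a-trimethyl-1,2,4a,5,6,7,8,8a-octahydronaphthalen-2-yl]methanol F9.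
- Dess–Martin periodinane gives (1R,2S,4aR,8aS)-1-ethenyl-5,5,8a-trimethyl-1,2,4a,5,6,7,8,8a-octahydronaphthalene-2-carbaldehyde F10.
- Pinnick oxidation (NaClO2, NaH2PO4, 2-methylbut-2-ene) gives (1R,2S,4aR,8aS)-1-ethenyl-5,5,8a-trimethyl-1,2,4a,5,6,7,8,8a-octahydronaphthalene-2-carboxylic acid F11.
- Me3SiCHN2 gives methyl (1R,2S,4aR,8aS)-1-ethenyl-5,5,8a-trimethyl-1,2,4a,5,6,7,8,8a-octahydronaphthalene-2-carboxylate F12.
- 9-BBN gives methyl (1R,2S,4aR,8aS)-1-[2-(9-borabicyclo[3.3.1]nonan-9-yl)ethyl]-5,5,8a-trimethyl-1,2,4a,5,6,7,8,8a-octahydronaphthalene-2-carboxylate F13, which is coupled with 21 under the conditions of step 14 to give 27 directly.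

## Further compounds

F1 | step 8 | (4R)-4-benzyl-3-[(2E,8E,10Z)-12-{[tert-butyl(dimethyl)silyl]oxy}-3,7,7-trimethyldodeca-2,8,10-trienoyl]-1,3-oxazolidin-2-one | O=C(/C=C(\C)CCCC(C)(C)/C=C/C=C\CO[Si](C)(C)C(C)(C)C)N1[C@H](Cc2ccccc2)COC1=O
F2 | step 8 | (4R)-4-benzyl-3-{[(1R,2S,4aR,8aR)-2-({[tert-butyl(dimethyl)silyl]oxy}methyl)-5,5,8a-trimethyl-1,2,4a,5,6,7,8,8a-octahydronaphthalen-1-yl]carbonyl}-1,3-oxazolidin-2-one | O=C([C@@H]1[C@@H](CO[Si](C)(C)C(C)(C)C)C=C[C@@H]2C(C)(C)CCC[C@@]12C)N1[C@H](Cc2ccccc2)COC1=O
F3 | step 14 | methyl (2Z)-4-hydroxy-3-iodobut-2-enoate | COC(=O)/C=C(\I)CO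
F4 | step 14 | methyl (2E)-5-[(1R,2S,4aR,8aS)-2-({[tert-butyl(dimethyl)silyl]oxy}methyl)-5,5,8a-trimethyl-1,2,4a,5,6,7,8,8a-octahydronaphthalen-1-yl]-3-(hydroxymethyl)pent-2-enoate | COC(=O)/C=C(\CC[C@@H]1[C@@H](CO[Si](C)(C)C(C)(C)C)C=C[C@@H]2C(C)(C)CCC[C@@]12C)CO
F5 | step 5 | (5E,7Z)-9-{[tert-butyl(dimethyl)silyl]oxy}-4,4-dimethylnona-5,7-dien-1-ol | OCCCC(C)(C)/C=C/C=C\CO[Si](C)(C)C(C)(C)C
F6 | step 5 | tert-butyl{[(2Z,4E)-9-iodo-6,6-dimethylnona-2,4-dien-1-yl]oxy}dimethylsilane | ICCCC(C)(C)/C=C/C=C\CO[Si](C)(C)C(C)(C)C
F7 | step 5 | [(5E,7Z)-9-{[tert-butyl(dimethyl)silyl]oxy}-4,4-dimethylnona-5,7-dien-1-yl]copper | [Cu]CCCC(C)(C)/C=C/C=C\CO[Si](C)(C)C(C)(C)C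
F8 | step 9 | S-ethyl (1R,2S,4aR,8aR)-2-({[tert-butyl(dimethyl)silyl]oxy}methyl)-5,5,8a-trimethyl-1,2,4a,5,6,7,8,8a-octahydronaphthalene-1-carbothioate | CCSC(=O)[C@@H]1[C@@H](CO[Si](C)(C)C(C)(C)C)C=C[C@@H]2C(C)(C)CCC[C@@]12C
F9 | step 16 | [(1R,2S,4aR,8aS)-1-ethenyl-5,5,8a-trimethyl-1,2,4a,5,6,7,8,8a-octahydronaphthalen-2-yl]methanol | C=C[C@@H]1[C@@H](CO)C=C[C@@H]2C(C)(C)CCC[C@@]12C
F10 | step 16 | (1R,2S,4aR,8aS)-1-ethenyl-5,5,8a-trimethyl-1,2,4a,5,6,7,8,8a-octahydronaphthalene-2-carbaldehyde | C=C[C@@H]1[C@@H](C=O)C=C[C@@H]2C(C)(C)CCC[C@@]12C
F11 | step 16 | (1R,2S,4aR,8aS)-1-ethenyl-5,5,8a-trimethyl-1,2,4a,5,6,7,8,8a-octahydronaphthalene-2-carboxylic acid | C=C[C@@H]1[C@@H](C(=O)O)C=C[C@@H]2C(C)(C)CCC[C@@]12C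
F12 | step 16 | methyl (1R,2S,4aR,8aS)-1-ethenyl-5,5,8a-trimethyl-1,2,4a,5,6,7,8,8a-octahydronaphthalene-2-carboxylate | C=C[C@@H]1[C@@H](C(=O)OC)C=C[C@@H]2C(C)(C)CCC[C@@]12C
F13 | step 16 | methyl (1R,2S,4aR,8aS)-1-[2-(9-borabicyclo[3.3.1]nonan-9-yl)ethyl]-5,5,8a-trimethyl-1,2,4a,5,6,7,8,8a-octahydronaphthalene-2-carboxylate | C1CC2CCCC(C1)B2CC[C@@H]1[C@@H](C(=O)OC)C=C[C@@H]2C(C)(C)CCC[C@@]12C
A1 | alternative 1 | methyl 3-bromo-2-hydroxy-4-{5-[(methanesulfonyl)oxy]-2-methylpentan-2-yl}-5-methyl-6-[4-(trimethylsilyl)but-3-yn-1-yl]benzoate | COC(=O)c1c(O)c(Br)c(C(C)(C)CCCOS(C)(=O)=O)c(C)c1CCC#C[Si](C)(C)C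
A2 | alternative 1 | methyl (8aS)-4-bromo-5,5,8a-trimethyl-3-oxo-1-[4-(trimethylsilyl)but-3-yn-1-yl]-3,5,6,7,8,8a-hexahydronaphthalene-2-carboxylate | C[Si](C)(C)C#CCCC1=C(C(=O)OC)C(=O)C(Br)=C2C(C)(C)CCC[C@@]12C
A3 | alternative 2 | methyl (2Z)-3-[(1S,4aS,8aR)-4a,8,8-trimethyl-4a,5,6,7,8,8a-hexahydro-1H-isochromen-1-yl]prop-2-enoate | COC(=O)/C=C\[C@@H]1OC=C[C@]2(C)CCCC(C)(C)[C@@H]12
A4 | alternative 2 | methyl (1R,2S,4aR,8aR)-1-formyl-5,5,8a-trimethyl-1,2,4a,5,6,7,8,8a-octahydronaphthalene-2-carboxylate | O=C[C@@H]1[C@@H](C(=O)OC)C=C[C@@H]2C(C)(C)CCC[C@@]12C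
A5 | alternative 3 | methyl (3S)-2-bromo-6-{[tert-butyl(dimethyl)silyl]oxy}-3-{(1R,2R)-2-[(Z)-2-iodoethenyl]-1,3,3-trimethylcyclohexyl}hexanoate (both C2 epimers) | COC(=O)C(Br)[C@@H](CCCO[Si](C)(C)C(C)(C)C)[C@]1(C)CCCC(C)(C)[C@H]1/C=C\I
A6 | alternative 3 | methyl (1R,2S,4aR,8aS)-1-(3-{[tert-butyl(dimethyl)silyl]oxy}propyl)-5,5,8a-trimethyl-1,2,4a,5,6,7,8,8a-octahydronaphthalene-2-carboxylate | CC(C)(C)[Si](C)(C)OCCC[C@@H]1[C@@H](C(=O)OC)C=C[C@@H]2C(C)(C)CCC[C@@]12C
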